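**Retrosynthetic overview**

1. The target is numbered as (1R,5S,8R,9R)-3-allyl-5-methoxy-9-methyl-8-(3,4,5-trimethoxyphenyl)-6-oxabicyclo[3.2.2]non-3-ene-2,7-dione. The last disconnection is the O6–C5 bond of the δ-lactone bridge, which leads back to a monocyclic cycloheptenone with a dimethyl ketal at C5 and a tert-butyl ester on C1.
2. The strategy rests on the bridgehead C1–H: in the seven-membered carbocycle C1–C2–C3–C4–C5–C9–C8 it is a malonyl-type carbon between the C2 ring ketone and the aryl-bearing C8. Removing C1 with its carboxyl leaves a six-membered 2-allyl-4,4-dimethoxy-5-methyl-6-arylcyclohex-2-enone, so C1 is inserted with a diazoacetate (bonds C1–C2 and C1–C8).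
3. That cyclohexenone is the p-quinone monoketal of 2-allyl-4-methoxyphenol plus a methyl group (enantioselective copper-catalysed conjugate addition, sets C9) and an aryl group (palladium α-arylation, sets C8 trans to C9).
4. Ring order: six-membered carbocycle (from the arene), then seven-membered carbocycle (step 6), then the lactone ring that completes the bicycle (step 7).

Key step: step 6

Remark: the copper/phosphoramidite catalyst is assumed to show on dienone 5 the same sense of induction as on unsubstituted 4,4-dimethoxycyclohexadienone; the ligand antipode that delivers the 5R ketone is the one to use. C1 of 11 and 12 is an enolisable centre; both are drawn as the 1R epimer that closes to the target.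

**Route**

Step 1
Reactants: 1 4-methoxyphenol; 2 allyl bromide
Product: 3 1-(allyloxy)-4-methoxybenzene
Conditions: K2CO3, acetone, reflux
Reagents that add atoms: none
Why: Williamson ether synthesis, the phenoxide displacing bromide from the allylic halide; no stereocentre is formed.

Step 2
Reactants: 3 1-(allyloxy)-4-methoxybenzene
Product: 4 2-allyl-4-methoxyphenol
Conditions: PhNEt2, 200 °C
Reagents that add atoms: none
Why: Aromatic Claisen rearrangement followed by tautomerisation; the para position is blocked by the methoxy group and the two ortho positions are equivalent, so one allylphenol should form.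

Step 3
Reactants: 4 2-allyl-4-methoxyphenol
Product: 5 2-allyl-4,4-dimethoxycyclohexa-2,5-dien-1-one
Conditions: PhI(OAc)2, MeOH, 0 °C
Reagents that add atoms: methanol, CO
Why: Hypervalent-iodine oxidative dearomatisation of a p-methoxyphenol, methanol adding at the methoxy-bearing para carbon to give the p-quinone monoketal while the allyl group is left alone.

Step 4
Reactants: 5 2-allyl-4,4-dimethoxycyclohexa-2,5-dien-1-one
Product: 7 (R)-2-allyl-4,4-dimethoxy-5-methylcyclohex-2-en-1-one, via methylzinc dienolate 6 (not isolated)
Conditions: Cu(OTf)2 (2 mol%), (S)-binaphthol bis[(R)-1-phenylethyl]amine phosphoramidite (4 mol%), Me2Zn, toluene, −25 °C; then pH 7 buffer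
Reagents that add atoms: dimethylzinc, C[Zn]C
Why: Copper-catalysed enantioselective conjugate addition of a dialkylzinc to a cyclohexadienone monoketal, in which methyl should add at C5 of the unsubstituted enone arm (the α-allyl arm is much less reactive) and the chiral copper–phosphoramidite complex selects the face of C5=C6 to set C5 as R.

Step 5
Reactants: 7 (R)-2-allyl-4,4-dimethoxy-5-methylcyclohex-2-en-1-one; 8 5-bromo-1,2,3-trimethoxybenzene
Product: 9 (5R,6S)-2-allyl-4,4-dimethoxy-5-methyl-6-(3,4,5-trimethoxyphenyl)cyclohex-2-en-1-one
Conditions: Pd2(dba)3 (2 mol%), Xantphos (5 mol%), NaOtBu, THF, 60 °C; then DBU (cat.), CH2Cl2, rt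
Reagents that add atoms: none
Why: Palladium-catalysed α-arylation of the ketone enolate at C6, the only enolisable position because C4 is quaternary; the product is an epimerisable α-aryl ketone, so the base treatment should settle it as the trans 5-methyl/6-aryl isomer (6S).

Step 6
Reactants: 9 (5R,6S)-2-allyl-4,4-dimethoxy-5-methyl-6-(3,4,5-trimethoxyphenyl)cyclohex-2-en-1-one; 10 tert-butyl diazoacetate
Product: 11 tert-butyl (1R,6R,7R)-3-allyl-5,5-dimethoxy-6-methyl-2-oxo-7-(3,4,5-trimethoxyphenyl)cyclohept-3-ene-1-carboxylate
Conditions: BF3·OEt2 (30 mol%), 10 (2 equiv, slow addition), CH2Cl2, −78 → −40 °C; Et3N quench at −40 °C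
Reagents that add atoms: none
Why: BF3 activates the C1 carbonyl of 9, the diazo carbon of 10 adds to it, and the β-oxido alkyldiazonium ion loses N2 as the antiperiplanar C6 (CHAr) shifts to the diazo carbon, forming the new carbon's bonds to C1 and to C6 in one operation; the closest known reaction type is the Tiffeneau–Demjanov-type homologation of conjugated cyclic ketones with diazoacetic esters. The seven-membered carbocycle arises by enlargement of the six-membered ring through this 1,2-shift and not by a cyclisation, so no closure mode has to be met. The migrating carbon keeps its configuration, so the trans methyl/aryl relationship of 9 reappears unchanged as 6R,7R in 11. The new malonyl centre C1 is not controlled here: it is an enolisable β-keto ester carbon, drawn 1R, and it is settled only when the lactone closes in step 7. The selectivity needed is migration of the saturated benzylic C6 rather than the alkenyl C2; this is expected because alkenyl carbons migrate poorly in acid-promoted diazoacetate insertions into enones, the electron-rich benzylic carbon carries the developing positive charge well, and only C6 migration keeps the enone conjugated. The allylic dimethyl ketal should survive because its oxocarbenium ion would be conjugated to the electron-poor enone, the Lewis acid is substoichiometric and the quench is cold.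

Step 7
Reactants: 11 tert-butyl (1R,6R,7R)-3-allyl-5,5-dimethoxy-6-methyl-2-oxo-7-(3,4,5-trimethoxyphenyl)cyclohept-3-ene-1-carboxylate
Product: 13 (1R,5S,8R,9R)-3-allyl-5-methoxy-9-methyl-8-(3,4,5-trimethoxyphenyl)-6-oxabicyclo[3.2.2]non-3-ene-2,7-dione, via β-keto acid 12 (not isolated)
Conditions: TFA/CH2Cl2 (1:4), 0 °C
Reagents that add atoms: none
Why: Trifluoroacetic acid removes the tert-butyl group as isobutene and ionises the ketal to a methoxy-oxocarbenium ion, which the carboxyl oxygen captures across the ring to give the cyclic pseudo-ester (acid-mediated lactonisation of a tert-butyl ester onto a ketal); the C1 epimers interconvert through the enol, and closure is expected from the 1R epimer because only then does the oxygen reach the ketal carbon on the face anti to the neighbouring C6 methyl, which sets that carbon (C5 of the target) as S and fixes C1 as a bridgehead that can no longer enolise.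

**Compound list**

1 | 4-methoxyphenol | COc1ccc(O)cc1 | starting material
2 | allyl bromide | C=CCBr | starting material
3 | 1-(allyloxy)-4-methoxybenzene | C=CCOc1ccc(OC)cc1 | intermediate
4 | 2-allyl-4-methoxyphenol | C=CCc1cc(OC)ccc1O | intermediate
5 | 2-allyl-4,4-dimethoxycyclohexa-2,5-dien-1-one | C=CCC1=CC(OC)(OC)C=CC1=O | intermediate
6 | methylzinc dienolate of 7 (zinc on O1, double bonds C1=C6 and C2=C3, 5R) | C=CCC1=CC(OC)(OC)[C@H](C)C=C1O[Zn]C | intermediate
7 | (R)-2-allyl-4,4-dimethoxy-5-methylcyclohex-2-en-1-one | C=CCC1=CC(OC)(OC)[C@H](C)CC1=O | intermediate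
8 | 5-bromo-1,2,3-trimethoxybenzene | COc1cc(Br)cc(OC)c1OC | starting material
9 | (5R,6S)-2-allyl-4,4-dimethoxy-5-methyl-6-(3,4,5-trimethoxyphenyl)cyclohex-2-en-1-one (methyl and aryl trans) | C=CCC1=CC(OC)(OC)[C@H](C)[C@@H](c2cc(OC)c(OC)c(OC)c2)C1=O | intermediate
10 | tert-butyl diazoacetate | CC(C)(C)OC(=O)C=[N+]=[N-] | starting material
11 | tert-butyl (1R,6R,7R)-3-allyl-5,5-dimethoxy-6-methyl-2-oxo-7-(3,4,5-trimethoxyphenyl)cyclohept-3-ene-1-carboxylate (ester cis to aryl, aryl trans to methyl) | C=CCC1=CC(OC)(OC)[C@H](C)[C@@H](c2cc(OC)c(OC)c(OC)c2)[C@@H](C(=O)OC(C)(C)C)C1=O | intermediate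
12 | (1R,6R,7R)-3-allyl-5,5-dimethoxy-6-methyl-2-oxo-7-(3,4,5-trimethoxyphenyl)cyclohept-3-ene-1-carboxylic acid | C=CCC1=CC(OC)(OC)[C@H](C)[C@@H](c2cc(OC)c(OC)c(OC)c2)[C@@H](C(=O)O)C1=O | intermediate
13 | (1R,5S,8R,9R)-3-allyl-5-methoxy-9-methyl-8-(3,4,5-trimethoxyphenyl)-6-oxabicyclo[3.2.2]non-3-ene-2,7-dione | C=CCC1=C[C@@]2(OC)OC(=O)[C@@H](C1=O)[C@H](c1cc(OC)c(OC)c(OC)c1)[C@H]2C | target

Total step count: 7. Longest linear sequence: 7 steps (1 → 13).

**Steps most likely to fail**

Step 6. The diazoacetate may add too slowly to the hindered, conjugated carbonyl. The Lewis acid would then ionise the ketal, with loss of methanol and aromatisation of the ring, or the alkenyl carbon would migrate in place of the benzylic one. The fallback sets out from 9 and separates ring enlargement from carboxylation. A much more nucleophilic diazoalkane, (trimethylsilyl)diazomethane, is used with Me3Al in CH2Cl2 at −78 °C and should give the α-silyl cycloheptenone F1. K2CO3 in MeOH then removes the silyl group of F1 to give the ring-enlarged cycloheptenone F2, whose only enolisable position is the new CH2 between the ketone and CHAr. LiHMDS in THF at −78 °C followed by CO2 should convert F2 into the lithium β-keto carboxylate F3. Running the cold solution of F3 into TFA/CH2Cl2 at 0 °C liberates the β-keto acid, and the route is rejoined at 12.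

Step 7. The lactone may close on the wrong face of the seven-membered ring, starting from the C1 epimer with the carboxyl trans to the aryl group, or the free β-keto acid may lose CO2 before the ketal ionises. The fallback sets out from 11 and fixes C1 before closure. NBS with catalytic Et3N in CH2Cl2 at −20 °C should brominate the enol at C1 anti to the neighbouring aryl group and give the bromo keto ester F4, a quaternary centre that cannot epimerise and holds the ester cis to the aryl group. TFA/CH2Cl2 at 0 °C can then close the lactone of F4 only on the aryl face, giving the bridgehead bromo lactone F5. Bu3SnH with AIBN in toluene at 80 °C replaces the bridgehead bromine of F5 by hydrogen, necessarily with retention; the stannane is used in excess so that hydrogen transfer outruns any radical cyclisation onto the allyl group. The route is rejoined at 13.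

Step 5. Heck-type arylation or palladium-hydride isomerisation of the allyl group, or base-induced degradation of the enone ketal, may compete with enolate arylation. The fallback sets out from 7 and uses neither palladium nor strong base at the arylation stage. LDA and TMSCl in THF at −78 °C give the silyl dienol ether F6. The aryl donor is mesityl(3,4,5-trimethoxyphenyl)iodonium tetrafluoroborate F7, prepared from 3,4,5-trimethoxyphenylboronic acid and MesI(OAc)2 with BF3·OEt2 in CH2Cl2. Cu(OTf)2 (10 mol%) in CH2Cl2 at rt should transfer the trimethoxyphenyl group of F7 to C6 of F6, the mesityl group staying on iodine. Brief DBU equilibration then gives the trans isomer, and the route is rejoined at 9.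

**Further compounds**

F1 | step 6 | (5R,6S)-2-allyl-4,4-dimethoxy-5-methyl-6-(3,4,5-trimethoxyphenyl)-7-(trimethylsilyl)cyclohept-2-en-1-one (C7 epimers) | C=CCC1=CC(OC)(OC)[C@H](C)[C@@H](c2cc(OC)c(OC)c(OC)c2)C([Si](C)(C)C)C1=O
F2 | step 6 | (5R,6S)-2-allyl-4,4-dimethoxy-5-methyl-6-(3,4,5-trimethoxyphenyl)cyclohept-2-en-1-one | C=CCC1=CC(OC)(OC)[C@H](C)[C@@H](c2cc(OC)c(OC)c(OC)c2)CC1=O
F3 | step 6 | lithium (6R,7R)-3-allyl-5,5-dimethoxy-6-methyl-2-oxo-7-(3,4,5-trimethoxyphenyl)cyclohept-3-ene-1-carboxylate (C1 epimers) | C=CCC1=CC(OC)(OC)[C@H](C)[C@@H](c2cc(OC)c(OC)c(OC)c2)C(C(=O)[O-])C1=O.[Li+]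
F4 | step 7 | tert-butyl (1S,6R,7S)-3-allyl-1-bromo-5,5-dimethoxy-6-methyl-2-oxo-7-(3,4,5-trimethoxyphenyl)cyclohept-3-ene-1-carboxylate | C=CCC1=CC(OC)(OC)[C@H](C)[C@@H](c2cc(OC)c(OC)c(OC)c2)[C@@](Br)(C(=O)OC(C)(C)C)C1=O
F5 | step 7 | (1S,5S,8S,9R)-3-allyl-1-bromo-5-methoxy-9-methyl-8-(3,4,5-trimethoxyphenyl)-6-oxabicyclo[3.2.2]non-3-ene-2,7-dione | C=CCC1=C[C@@]2(OC)OC(=O)[C@@](Br)(C1=O)[C@H](c1cc(OC)c(OC)c(OC)c1)[C@H]2C
F6 | step 5 | {[(3R)-6-allyl-4,4-dimethoxy-3-methylcyclohexa-1,5-dien-1-yl]oxy}trimethylsilane | C=CCC1=CC(OC)(OC)[C@H](C)C=C1O[Si](C)(C)C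
F7 | step 5 | mesityl(3,4,5-trimethoxyphenyl)iodonium tetrafluoroborate | COc1cc([I+]c2c(C)cc(C)cc2C)cc(OC)c1OC.F[B-](F)(F)F
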